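The data are simulated from invented constants.

Add up the amounts at 25 h. In Saturday's run target and side product hold 27.9% of the substrate charged, so a rest R = 72.1% has reached neither.

| flask | substrate | gas | remark | time |
|---|---|---|---|---|
| Friday's | 0.061 M | 7.4 mM (held) | run made earlier |  |
| Saturday's | 0.15 M | 7.4 mM (held) | run made earlier |  |
| Sunday's | 0.36 M | 7.4 mM (held) | run made earlier |  |
| north-east | 0.050 M | 7.4 mM (held) |  | 25 h |
| west | 0.10 M | 7.4 mM (held) |  | 25 h |
| south-east | 0.20 M | 7.4 mM (held) |  | 25 h |
| east | 0.40 M | 7.4 mM (held) |  | 25 h |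

| run | time / h | target / % | side product / % |
|---|---|---|---|
| Friday's | 2.00 | 0.2 | 1.1 |
| Friday's | 6.00 | 1.6 | 3.9 |
| Friday's | 12.0 | 6.4 | 5.9 |
| Friday's | 20.0 | 13.8 | 8.1 |
| Friday's | 25.0 | 17.9 | 8.3 |
| Saturday's | 5.00 | 0.9 | 3.7 |
| Saturday's | 10.0 | 4.4 | 5.8 |
| Saturday's | 15.0 | 8.9 | 7.7 |
| Saturday's | 20.0 | 13.5 | 8.3 |
| Saturday's | 25.0 | 18.4 | 9.5 |
| Sunday's | 2.00 | 0.4 | 1.6 |
| Sunday's | 4.00 | 0.2 | 2.9 |
| Sunday's | 8.00 | 2.4 | 6.1 |
| Sunday's | 12.0 | 4.7 | 8.7 |
| Sunday's | 25.0 | 17.0 | 11.8 |

(readings scatter by 0.3 percentage points)

- the numbers in the tables scatter with a standard deviation of 0.3 percentage points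
- at the start none of the gas is in solution
- "hardly changes" means that all values lie within two and a half points (for a concentration: within two and a half percent of the largest)

* share of target in all that became target or side product for north-east, west, south-east, east, in this order
* the shape of the row from first to last (falls, then rises / hardly changes / falls all the way / rises all the way / rises, then falls)

How long will that rest take to come through? We divide R by s, the fraction of the charge that the target gains per hour late in the run. We reckon this in two flasks that share no reading.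

Saturday's run, 15.0 h to 25.0 h: s = 0.00950 h⁻¹, R/s = 75.9 h

Sunday's run, 12.0 h to 25.0 h: s = 0.00946 h⁻¹, R = 71.2%, R/s = 75.3 h

The charges are 0.15 M and 0.36 M, yet the two figures agree, so we trust their mean, τ = 75.6 h. We call τ the store lifetime: the rest at the end of a run over the target's late hourly gain. Friday's run, over 12.0 h to 25.0 h, gives 83.4 h, which is longer, so we take the figure as good to some 7.80 h.

At 3.02 times the length of a run, τ says that these flasks are read in mid-passage. The read shares at 25 h are 68.3%, 65.9% and 59.0%, falling as the charge rises.

The forecast gives 69%, 67%, 64% and 59%, a row that falls all the way, on the ground that the target's percentage stays nearly level with charge while the side product's rises, so “that path has a somewhat higher order in substrate”.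

The flasks give 69.5%, 67.7%, 64.4% and 58.5%, a row that falls all the way, so the forecast stands.

    substrate → intermediate A (k = 0.00140 min⁻¹)
    substrate + partner → intermediate B (k = 2.20 L mol⁻¹ min⁻¹)
    partner + intermediate B → intermediate C (k = 0.390 L mol⁻¹ min⁻¹)
    intermediate A → side product (k = 0.00190 min⁻¹)
    intermediate C → target (k = 2.10 × 10⁻⁴ min⁻¹)
    gas ⇌ partner, rate k6*(csat - [partner]) (kL = 0.740 min⁻¹)

East's share is low because it is read at 25.0 h and not ten times later : at 250 h it is 86.8%. At 25.0 h east's intermediate C, the resting state, holds 68.8%. The wait to 250 h is 2.98 store lifetimes, which leaves 3.49% against 4.17% in the flask. In north-east the same count leaves 3.62% of 71.3% against 4.28% in the flask, and over that wait its share climbs from 69.5% to 90.9%.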